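**Plan**
- Retrosynthesis: the first cut is the C–C bond between the quaternary C2 of the chroman-4-one ring and the CH2 on C2 of the 4H-chromen-4-one ring (retro vinylogous Mukaiyama–Michael), which gives two copies of one 2-methylchromone. Then come the two side-chain C=O groups (retro-Wacker to allyl), the two aryl–allyl bonds (retro-Stille to a 5-triflate) and the O-benzyl bonds, back to noreugenin.
- Forward: both bicyclic ring systems come intact from noreugenin and no ring is built. The monomer is O-silylated once to a single batch of benzopyrylium salt; part of it is deprotonated to the silyl dienol ether and joined to the rest, and the pyranone ring of the acceptor half becomes the chroman-4-one.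
- Enabling feature: the 2-methyl-4H-pyran-4-one ring is ambident. O-silylation at C4=O gives a benzopyrylium that is electrophilic at C2 and acidic at the 2-CH3. Its anhydrobase (2-methylidene-2H-chromene) is nucleophilic at that CH2. The target's chromanone C2 (bearing O1, CH3, C3H2) and the CH2 on the chromone C2 are these two sites of one monomer.
- Stereochemistry: the only stereocentre (chromanone C2, R) is set in the key step by a chiral anion-binding catalyst that controls the face of the benzopyrylium. Only neutral or weakly acidic steps follow, since base would open the β-aryloxy ketone and could aldolise a 5-acetonyl group onto C4=O.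
- Helpers: the ketones are carried as allyl groups and the 7-OH as a benzyl ether; the TBS groups are carried only through the moisture-sensitive compounds 5 to 7 and leave on hydrolysis.

Key step: step 6

Remark: noreugenin is taken as commercially available. The 2-oxopropyl groups are masked as allyl because an ArCH2C(=O)CH3 unit is more acidic than the chromone 2-CH3 and would be enolised and silylated first.

**Step 1**
Reactants: 1 noreugenin (5,7-dihydroxy-2-methyl-4H-chromen-4-one)
Product: 2 7-(benzyloxy)-5-hydroxy-2-methyl-4H-chromen-4-one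
Conditions: BnBr (1.05 equiv), K2CO3 (1.2 equiv), acetone, reflux
Reagents that add atoms: benzyl bromide, BrCc1ccccc1
Why: Williamson ether synthesis; the 5-OH is tied up in a hydrogen bond to the C4 carbonyl, so the more acidic 7-OH (para to the carbonyl-bearing carbon) should be the one deprotonated and benzylated.

**Step 2**
Reactants: 2 7-(benzyloxy)-5-hydroxy-2-methyl-4H-chromen-4-one
Product: 3 7-(benzyloxy)-2-methyl-4-oxo-4H-chromen-5-yl trifluoromethanesulfonate
Conditions: Tf2O (1.2 equiv), pyridine, CH2Cl2, 0 °C to rt
Reagents that add atoms: trifluoromethanesulfonic anhydride, O=S(=O)(OS(=O)(=O)C(F)(F)F)C(F)(F)F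
Why: O-sulfonylation of the remaining chelated phenol should give the aryl triflate needed for cross-coupling, with the chromone and benzyl ether inert.

**Step 3**
Reactants: 3 7-(benzyloxy)-2-methyl-4-oxo-4H-chromen-5-yl trifluoromethanesulfonate
Product: 4 7-(benzyloxy)-2-methyl-5-(prop-2-en-1-yl)-4H-chromen-4-one
Conditions: allylSnBu3 (1.3 equiv), Pd(PPh3)4 (5 mol %), LiCl (3 equiv), 1,4-dioxane, 100 °C
Reagents that add atoms: allyltributylstannane, C=CC[Sn](CCCC)(CCCC)CCCC
Why: Stille coupling of an aryl triflate with an allylstannane (LiCl assists transmetalation) should install a three-carbon chain that is inert to silyl triflates and is a latent methyl ketone.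

**Step 4**
Reactants: 4 7-(benzyloxy)-2-methyl-5-(prop-2-en-1-yl)-4H-chromen-4-one
Product: 5 7-(benzyloxy)-4-[(tert-butyldimethylsilyl)oxy]-2-methyl-5-(prop-2-en-1-yl)chromenylium trifluoromethanesulfonate
Conditions: TBSOTf (1.05 equiv, freshly distilled), toluene, 60 °C, 1 h, Ar; kept as a stock solution under Ar and used the same day in steps 5 and 6
Reagents that add atoms: tert-butyldimethylsilyl trifluoromethanesulfonate, CC(C)(C)[Si](C)(C)OS(=O)(=O)C(F)(F)F
Why: O-silylation of the vinylogous-ester carbonyl of a chromone by a silyl triflate should give the aromatic 4-siloxybenzopyrylium triflate (the known activation of chromones for Mukaiyama-type additions), with the allyl group and the benzyl ether inert to the silyl triflate.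

**Step 5**
Reactants: 5 7-(benzyloxy)-4-[(tert-butyldimethylsilyl)oxy]-2-methyl-5-(prop-2-en-1-yl)chromenylium trifluoromethanesulfonate (about half of the stock solution from step 4)
Product: 6 {[7-(benzyloxy)-2-methylidene-5-(prop-2-en-1-yl)-2H-chromen-4-yl]oxy}(tert-butyl)dimethylsilane
Conditions: solution of 5 added slowly to Et3N (3 equiv), Et2O, –78 to 0 °C; pentane, filtration under Ar, concentration; crude 6 used at once
Reagents that add atoms: none
Why: Deprotonation of a 2-methylpyrylium salt to its anhydrobase (the second half of a soft enolisation with R3SiOTf/Et3N) should give the silyl dienol ether, since the 2-CH3 of 5 is the only position whose deprotonation leaves the benzene ring intact, and inverse addition into excess amine keeps unreacted cation from meeting 6.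

**Step 6**
Reactants: 5 7-(benzyloxy)-4-[(tert-butyldimethylsilyl)oxy]-2-methyl-5-(prop-2-en-1-yl)chromenylium trifluoromethanesulfonate (the remaining stock solution); 6 {[7-(benzyloxy)-2-methylidene-5-(prop-2-en-1-yl)-2H-chromen-4-yl]oxy}(tert-butyl)dimethylsilane
Product: 8 7-(benzyloxy)-2-{[(2R)-7-(benzyloxy)-2-methyl-4-oxo-5-(prop-2-en-1-yl)-3,4-dihydro-2H-chromen-2-yl]methyl}-5-(prop-2-en-1-yl)-4H-chromen-4-one, via bis-silylated adduct triflate 7 (not isolated)
Conditions: 5 in toluene, cooled to –78 °C; chiral anion-binding H-bond-donor catalyst (tetrakis-triazole on trans-1,2-diaminocyclohexane, 10 mol %; the catalyst enantiomer that leads to the 2R product is to be fixed in a first screen); 6 (1.1 equiv) in toluene by syringe pump, –78 °C; then 1 M HCl, THF, 0 °C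
Reagents that add atoms: none
Why: Proposed new method: 6, the anhydrobase of cation 5, attacks C2 of 5 through its exocyclic CH2 in a vinylogous Mukaiyama–Michael addition, which re-aromatises the donor ring to a 4-siloxybenzopyrylium and dearomatises the acceptor ring to a 4-siloxy-2H-chromene, so one aromatic cation is traded for another and the net change is a C–C σ bond for a C=C π bond; aqueous acid then removes both silyl groups from 7. The closest known reaction type is the anion-binding-catalysed enantioselective Mukaiyama-type addition of silyl ketene acetals to 4-siloxybenzopyrylium triflates made from chromones, together with the classical attack of methylenepyran anhydrobases on pyrylium salts; new here are the dienol ether nucleophile and the tetrasubstituted carbon. No ring is closed in this step. The new stereocentre (chromanone C2, R) should be controlled by the chiral H-bond donor, which holds the triflate over one face of the planar cation in a tight ion pair in toluene so that 6 enters from the open face. The step needs C2 rather than C4 attack on the cation (the normal course of additions to 4-siloxybenzopyrylium ions), CH2 rather than C3 attack on the donor (only CH2 attack restores the aromatic cation), no second addition to the product cation (its C2 now carries a neopentyl-type branch, and slow addition keeps 6 low) and no attack by the allyl groups (monosubstituted alkenes are far weaker π-nucleophiles than the dienol ether). Proton transfer between 5 and 6 is degenerate, because each is the conjugate acid or base of the other, so it should cost no material.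

**Step 7**
Reactants: 8 7-(benzyloxy)-2-{[(2R)-7-(benzyloxy)-2-methyl-4-oxo-5-(prop-2-en-1-yl)-3,4-dihydro-2H-chromen-2-yl]methyl}-5-(prop-2-en-1-yl)-4H-chromen-4-one
Product: 9 7-(benzyloxy)-2-{[(2R)-7-(benzyloxy)-2-methyl-4-oxo-5-(2-oxopropyl)-3,4-dihydro-2H-chromen-2-yl]methyl}-5-(2-oxopropyl)-4H-chromen-4-one
Conditions: PdCl2 (20 mol %), CuCl (cat.), O2 (1 atm), DMF/H2O 7:1, rt
Reagents that add atoms: water, O
Why: Tsuji–Wacker oxidation: Markovnikov hydroxypalladation of both terminal alkenes and β-hydride elimination should give the two methyl ketones under near-neutral conditions that leave the C2 stereocentre (a β-aryloxy ketone) untouched.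

**Step 8**
Reactants: 9 7-(benzyloxy)-2-{[(2R)-7-(benzyloxy)-2-methyl-4-oxo-5-(2-oxopropyl)-3,4-dihydro-2H-chromen-2-yl]methyl}-5-(2-oxopropyl)-4H-chromen-4-one
Product: 10 7-hydroxy-2-{[(2R)-7-hydroxy-2-methyl-4-oxo-5-(2-oxopropyl)-3,4-dihydro-2H-chromen-2-yl]methyl}-5-(2-oxopropyl)-4H-chromen-4-one (CNP0319595.1)
Conditions: H2 (1 atm), 10% Pd/C, EtOAc, rt, stopped when both ethers are cleaved
Reagents that add atoms: none
Why: Catalytic hydrogenolysis of the two benzyl aryl ethers under neutral conditions should free both phenols without base-induced retro-oxa-Michael opening at C2 or aldol closure of the acetonyl groups onto C4, the chromone C2=C3 bond and the ketones being reduced more slowly.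

**Compound list**
1 | noreugenin (5,7-dihydroxy-2-methyl-4H-chromen-4-one) | Cc1cc(=O)c2c(O)cc(O)cc2o1 | starting material
2 | 7-(benzyloxy)-5-hydroxy-2-methyl-4H-chromen-4-one | Cc1cc(=O)c2c(O)cc(OCc3ccccc3)cc2o1 | intermediate
3 | 7-(benzyloxy)-2-methyl-4-oxo-4H-chromen-5-yl trifluoromethanesulfonate | Cc1cc(=O)c2c(OS(=O)(=O)C(F)(F)F)cc(OCc3ccccc3)cc2o1 | intermediate
4 | 7-(benzyloxy)-2-methyl-5-(prop-2-en-1-yl)-4H-chromen-4-one | Cc1cc(=O)c2c(CC=C)cc(OCc3ccccc3)cc2o1 | intermediate
5 | 7-(benzyloxy)-4-[(tert-butyldimethylsilyl)oxy]-2-methyl-5-(prop-2-en-1-yl)chromenylium trifluoromethanesulfonate | Cc1cc(O[Si](C)(C)C(C)(C)C)c2c(CC=C)cc(OCc3ccccc3)cc2[o+]1.[O-]S(=O)(=O)C(F)(F)F | intermediate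
6 | {[7-(benzyloxy)-2-methylidene-5-(prop-2-en-1-yl)-2H-chromen-4-yl]oxy}(tert-butyl)dimethylsilane | C=C1C=C(O[Si](C)(C)C(C)(C)C)c2c(CC=C)cc(OCc3ccccc3)cc2O1 | intermediate
7 | 7-(benzyloxy)-2-({(2R)-7-(benzyloxy)-4-[(tert-butyldimethylsilyl)oxy]-2-methyl-5-(prop-2-en-1-yl)-2H-chromen-2-yl}methyl)-4-[(tert-butyldimethylsilyl)oxy]-5-(prop-2-en-1-yl)chromenylium trifluoromethanesulfonate (not isolated) | C=CCc1cc(OCc2ccccc2)cc2c1C(O[Si](C)(C)C(C)(C)C)=C[C@@](C)(Cc1cc(O[Si](C)(C)C(C)(C)C)c3c(CC=C)cc(OCc4ccccc4)cc3[o+]1)O2.[O-]S(=O)(=O)C(F)(F)F | intermediate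
8 | 7-(benzyloxy)-2-{[(2R)-7-(benzyloxy)-2-methyl-4-oxo-5-(prop-2-en-1-yl)-3,4-dihydro-2H-chromen-2-yl]methyl}-5-(prop-2-en-1-yl)-4H-chromen-4-one | C=CCc1cc(OCc2ccccc2)cc2c1C(=O)C[C@@](C)(Cc1cc(=O)c3c(CC=C)cc(OCc4ccccc4)cc3o1)O2 | intermediate
9 | 7-(benzyloxy)-2-{[(2R)-7-(benzyloxy)-2-methyl-4-oxo-5-(2-oxopropyl)-3,4-dihydro-2H-chromen-2-yl]methyl}-5-(2-oxopropyl)-4H-chromen-4-one | CC(=O)Cc1cc(OCc2ccccc2)cc2c1C(=O)C[C@@](C)(Cc1cc(=O)c3c(CC(C)=O)cc(OCc4ccccc4)cc3o1)O2 | intermediate
10 | 7-hydroxy-2-{[(2R)-7-hydroxy-2-methyl-4-oxo-5-(2-oxopropyl)-3,4-dihydro-2H-chromen-2-yl]methyl}-5-(2-oxopropyl)-4H-chromen-4-one | CC(=O)Cc1cc(O)cc2c1C(=O)C[C@@](C)(Cc1cc(=O)c3c(CC(C)=O)cc(O)cc3o1)O2 | target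

**Totals**
Total step count: 8. Longest linear sequence: 8 steps (1 → 2 → 3 → 4 → 5 → 6 → 8 → 9 → 10; the second portion of 5 enters step 6 as the electrophile).

**Steps most likely to fail**

Step 6 (proposed new method). The risk is poor facial selectivity: the uncatalysed ion pair may react alongside the catalyst-bound one, the catalyst may be held by the triflate of the product cation, and reversible addition could erode the configuration. Fallback, setting out from 5 and 6: the two are combined in CH2Cl2 at –78 °C without any chiral catalyst. This is the known reaction type of a silyl enol ether adding to C2 of a 4-siloxybenzopyrylium triflate made from a chromone, and it should give the racemic bis-silylated adduct triflate F1. Hydrolysis with 1 M HCl in THF should give the racemic protected dimer F2. Preparative SFC on a polysaccharide-carbamate chiral stationary phase then separates the (R)-enantiomer from the (S)-configured protected dimer F3, and the route is rejoined at 8.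

Step 7. The risks are Pd-mediated migration of the allyl double bonds into conjugation with the arenes, aldehyde formation through chelation of palladium by the peri C4 carbonyl, and incomplete oxidation of the second alkene. Fallback, setting out from 8: radical Markovnikov hydration (Co(acac)2 cat., PhSiH3, O2, THF/i-PrOH, rt, then PPh3) should give the bis(2-hydroxypropyl) compound F4 as a mixture of carbinol epimers, which is of no consequence. Oxidation with Dess–Martin periodinane (NaHCO3, CH2Cl2) converges on 9, where the route is rejoined.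

Step 5. The risks are premature, uncatalysed C–C coupling of freshly formed 6 with cation 5 that has not yet been deprotonated, and hydrolysis of 6 during isolation. Fallback, setting out from 4: 4 is added to LDA (1.1 equiv, THF, –78 °C) to give the lithium dienolate F5 by kinetic deprotonation of the 2-CH3, with no cation present. O-silylation with TBSCl/DMPU gives 6, where the route is rejoined.

**Further compounds**
F1 | step 6 | racemic bis-silylated adduct triflate (racemate of 7) | C=CCc1cc(OCc2ccccc2)cc2c1C(O[Si](C)(C)C(C)(C)C)=CC(C)(Cc1cc(O[Si](C)(C)C(C)(C)C)c3c(CC=C)cc(OCc4ccccc4)cc3[o+]1)O2.[O-]S(=O)(=O)C(F)(F)F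
F2 | step 6 | racemic protected dimer (racemate of 8) | C=CCc1cc(OCc2ccccc2)cc2c1C(=O)CC(C)(Cc1cc(=O)c3c(CC=C)cc(OCc4ccccc4)cc3o1)O2
F3 | step 6 | (S)-configured protected dimer (enantiomer of 8) | C=CCc1cc(OCc2ccccc2)cc2c1C(=O)C[C@](C)(Cc1cc(=O)c3c(CC=C)cc(OCc4ccccc4)cc3o1)O2
F4 | step 7 | 7-(benzyloxy)-2-{[(2R)-7-(benzyloxy)-5-(2-hydroxypropyl)-2-methyl-4-oxo-3,4-dihydro-2H-chromen-2-yl]methyl}-5-(2-hydroxypropyl)-4H-chromen-4-one (carbinol epimers) | CC(O)Cc1cc(OCc2ccccc2)cc2c1C(=O)C[C@@](C)(Cc1cc(=O)c3c(CC(C)O)cc(OCc4ccccc4)cc3o1)O2
F5 | step 5 | lithium 7-(benzyloxy)-2-methylidene-5-(prop-2-en-1-yl)-2H-chromen-4-olate | C=C1C=C(O[Li])c2c(CC=C)cc(OCc3ccccc3)cc2O1
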